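Late in the north run the complex with two exchanged reads 24.0 %, while a square-law rise from its earlier reading, 7.8 % at 30.0 min, leads to 55.5 %, so the exchanges have slowed by then.

| flask | starting complex | incoming ligand | remark | time |
|---|---|---|---|---|
| east | 0.25 M | 0.28 M | run made earlier |  |
| north | 0.25 M | 0.86 M | run made earlier |  |
| zeta | 0.25 M | 1.00 M |  | 2.5 h |
| eta | 0.25 M | 0.500 M |  | 2.5 h |

- east (time / min: complex with two exchanged / %): 20.0: 0.7; 40.0: 1.9; 60.0: 3.1; 80.0: 4.0
- north (time / min: complex with two exchanged / %): 6.00: 0.9; 15.0: 2.5; 30.0: 7.8; 80.0: 24.0

(standard deviation of a reading: 0.3 percentage points)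

- candidate steps: complex with two exchanged <-> isomer of the product; incoming ligand <-> dormant form; complex with one exchanged + incoming ligand -> leaving ligand + complex with two exchanged; starting complex + incoming ligand -> leaving ligand + complex with one exchanged

- which of these holds the largest part of the starting complex at the end of zeta (complex with one exchanged / starting complex / complex with two exchanged)
- which of these holds the largest part of the starting complex at the end of eta (complex with one exchanged / starting complex / complex with two exchanged)
- how much complex with two exchanged is there at the end of eta, in percent of the starting complex charged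

Take that 30.0 min reading as two consecutive exchanges with one rate constant k, the ligand still at its charge, and y the fraction with two exchanged:

k = √(2y) / (ligand charge × time) = 0.0153 L mol⁻¹ min⁻¹

Now rank the clocks. One exchange takes 65.3 min in zeta and 131 min in eta, whose run lasts 150 min. The ligand's own clock, the inverse of k times the complex charge, is 261 min, the slowest, and no ligand charge enters it. That clock is 1.74 times the run, so the ligand falls during the run: this clock puts it at 0.563 of its charge at the end of zeta or eta. As a rough reckoning, then, freeze it at the mean of its starting and final fractions, so that each exchange runs at one constant rate per complex: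

f = 0.782

θ = k × f × ligand charge × time = 0.897 in eta, 1.79 in zeta

This exposure, the exchanges on offer to each complex, leaves exp(−θ) as starting complex, θ·exp(−θ) with one exchanged, and 1 − (1 + θ)·exp(−θ) with two exchanged.

On north's last time the rule gives 0.914 and 23.3 %, against the reading of 24.0 %. So I commit to 40.8 %, 36.6 % and 22.7 % in eta, and 53.4 % with two exchanged in zeta.

The forecast names complex with two exchanged for zeta, starting complex for eta, and 20 % (13 % to 27 %), adding of eta: “Starting versus mono is close”.

Zeta ends with complex with two exchanged ahead at 38.0 %. Eta ends with starting complex ahead at 45.4 %, and its 18.8 % with two exchanged is lower than my 22.7 %, while the isomer of the product holds 11.2 %.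

    complex with two exchanged ⇌ isomer of the product (K = 1.90, k = 0.570 h⁻¹)
    incoming ligand ⇌ dormant form (K = 0.150, k = 0.420 h⁻¹)
    complex with one exchanged + incoming ligand → leaving ligand + complex with two exchanged (k = 1.90 L mol⁻¹ h⁻¹)
    starting complex + incoming ligand → leaving ligand + complex with one exchanged (k = 0.940 L mol⁻¹ h⁻¹)

Take a neighbour of eta charged with 0.20 M of ligand: the same f gives θ = 0.359, so 69.8 % starting complex and 5.09 % with two exchanged. That flask holds 72.8 % and 4.83 %, and keeps 49 % of its ligand, against 50 % in eta.

All runs were computed with constants of no real substance, and the scatter is random.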